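If two partners must both sit on a catalyst before they react, a flask with too much of one, the other held fixed, should run slower, and you can test that by subtraction, without any integral.

all flasks: catalyst 0.00250 M
- oak: substrate 0.0500 M; coupling partner 0.100 M
- maple: substrate 0.0300 M; coupling partner 0.0800 M
- larch: substrate 0.0500 M; coupling partner 0.200 M
- birch: substrate 0.150 M; coupling partner 0.100 M
- alder: substrate 0.360 M; coupling partner 0.100 M; time 12 min

- oak run (time / min: [substrate] / M): 0.68: 0.04956; 2.1: 0.04435; 4.0: 0.03699; 6.3: 0.02820; 9.0: 0.01805; 12: 0.00898
- maple run (time / min: [substrate] / M): 0.68: 0.02943; 2.1: 0.02498; 4.0: 0.01850; 6.3: 0.01146; 9.0: 0.00509; 12: 0.00153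
- larch run (time / min: [substrate] / M): 0.68: 0.04969; 2.1: 0.04555; 4.0: 0.03831; 6.3: 0.03037; 9.0: 0.02306; 12: 0.01588
- birch run (time / min: [substrate] / M): 0.68: 0.14963; 2.1: 0.14547; 4.0: 0.13955; 6.3: 0.13150; 9.0: 0.12322; 12: 0.11418

(readings scatter by 2 × 10⁻⁴ M)

- Overall: substrate + coupling partner -> product, with catalyst as catalyst.
- Constant volume, constant temperature.
- Readings of a species count what is bound in complexes too.
- "The second partner" is coupling partner.
- An order is taken over about fifteen percent of the charge, up and down.

- order of the initial rate in [substrate], near the charge of the oak run, the rate being that where two percent of its substrate are product (one fixed amount of product, the same in the runs compared)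
- order of the initial rate in [coupling partner], near the charge of the oak run, the rate being that where two percent of its substrate are product
- the maple run starts with 0.0200 M less of substrate and of coupling partner than the oak run, and with no product. Compared where both hold the same amount of substrate, once fifteen percent of what the maple run was charged with has turned into product, is the maple run faster, slower or alike (within a tenth)?
- substrate in the alder run at 12 min, as a share of the substrate charged
- which of these the readings show (the substrate pairs with itself / the product binds the second partner / the catalyst wakes slowly / the second partner is lost by itself / nothing beyond the main steps / the loaded catalyst dies)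

Read the tables against each other, taking the substrate lost per minute between 4.0 min and 9.0 min in each run. The oak run loses 0.00379 M min⁻¹. The larch run, with twice the coupling partner, loses less than the oak run, 0.00305 M min⁻¹. The birch run, charged with 0.150 M of substrate against 0.0500 M, also loses less than the oak run, 0.00327 M min⁻¹. So on these readings an excess of either partner goes with a lower rate, and I take the rate, once substrate is in excess, to follow [coupling partner]/[substrate].

In the birch run the coupling partner is the limiting reagent. Over that stretch [substrate] averages 0.131 M. Each substrate used takes one coupling partner, so [coupling partner] averages 0.0814 M. The rate multiplied by [substrate] and divided by [coupling partner], the crowding constant, is then 0.00527 M min⁻¹.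

Now my reckoning for the alder run. At its charge the constant gives 0.00146 M min⁻¹, which over 12 min makes 0.0176 M of product. Put that answer back in: with half of it made, the alder run holds 0.351 M of substrate and 0.0912 M of coupling partner. The rate there is lower than at the charge, 0.00137 M min⁻¹. That makes 0.0164 M of product, so I expect 95.4% of the substrate to remain.

The forecast gives an order of 0 in substrate and 0.15 in coupling partner, and it calls the maple run slower. It names as what the readings show: the catalyst wakes slowly. It leaves 95% of the substrate in the alder run, a little less than my figure. Its grounds: “This looks like the two competing for the catalyst”.

The alder run keeps 94.2% of its substrate at 12 min, so it made 0.0209 M of product, more than my 0.0164 M. Near the oak charge the order is 0.052 in substrate and 0.011 in coupling partner, the maple run against the oak run comes out alike, and what the readings show is this: the catalyst wakes slowly.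

    active catalyst + substrate ⇌ catalyst-substrate complex, settled at all times (195.0 L mol⁻¹)
    active catalyst + coupling partner ⇌ catalyst-reagent complex, settled at all times (102.0 L mol⁻¹)
    catalyst-substrate complex + catalyst-reagent complex → product + 2 active catalyst (2940 L mol⁻¹ min⁻¹)
    catalyst → active catalyst (1.848 min⁻¹)

Taken at the alder run's own midpoint, that amount gives a crowding constant of 0.00679 M min⁻¹, above the 0.00527 M min⁻¹ from the birch run. Carried to the birch run's midpoint on the way to half of its charge as product, the birch value gives a rate of 0.00293 M min⁻¹, hence 25.6 min, and the birch run takes 26.9 min.

(All runs were computed with constants of no real substance; the scatter is artificial.)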